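**Assumption (one line):** the Piancatelli closure puts the C12-OH trans to the C8 side chain. That C8 epimer is converted to the target's cis arrangement by base equilibration during the elimination in Step 12. Prostanoid numbering is used throughout: C1 is the ester carbon, C8–C12 the ring, C13–C20 the ω-chain.

## Retrosynthetic overview
1. Punaglandin 2 comes from the tri-acetate of a tri-TBS precursor. The α-chloroenone is made from the enone by epoxidation, chloride opening at C10 and elimination (Cl2 is excluded by the Z-olefin).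
2. The only ring (the cyclopentenone, with its C12 tertiary carbinol and the C8–C12 bond) forms by Piancatelli 4π-conrotatory electrocyclization of a 5-alkyl-2-furylcarbinol.
3. The furylcarbinol comes from 5-lithio-2-[(Z)-oct-2-enyl]furan and an α-silyloxy aldehyde.
4. The aldehyde (C5–C7 stereotriad) comes from D-xylose: C1–C4 chain extension by Wittig, then oxidation of the C5 carbinol of xylose (C8 here).

## Forward route

**Step 1**
Reactants: 1 D-xylose; 2 (2-carboxyethyl)triphenylphosphonium bromide
Product: 3 (3Z,5S,6R,7R)-5,6,7,8-tetrahydroxyoct-3-enoic acid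
Conditions: 2 (3 equiv), KOtBu (6 equiv), THF, 0 → 50 °C
Reagents that add atoms: none
Why: Wittig olefination of the open-chain aldehyde form of xylose with the carboxylate ylide attaches C1–C3 to xylose C1, which becomes C4. C2–C4 of xylose become C5–C7 and are untouched.

**Step 2**
Reactants: 3
Product: 4 methyl (5S,6R,7R)-5,6,7,8-tetrahydroxyoctanoate
Conditions: (i) H2 (1 atm), 10% Pd/C, MeOH, 25 °C; filter; (ii) Amberlyst-15 (H+), MeOH, 25 °C
Reagents that add atoms: methanol, CO
Why: Neutral hydrogenation saturates the alkene first, which avoids allylic hydrogenolysis. Acid-catalysed Fischer esterification in excess MeOH then opens any δ-lactone to the methyl ester. No stereocenter is touched.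

**Step 3**
Reactants: 4
Product: 5 methyl (5S,6R,7R)-5,6,7,8-tetrakis(TBSO)octanoate
Conditions: TBSOTf (6 equiv), 2,6-lutidine (10 equiv), CH2Cl2, 0 → 25 °C
Reagents that add atoms: tert-butyldimethylsilyl triflate, CC(C)(C)[Si](C)(C)OS(=O)(=O)C(F)(F)F
Why: Silylation with TBSOTf protects all four hydroxyls as base-stable ethers, which tolerate the later organolithium and Lewis-acid steps.

**Step 4**
Reactants: 5
Product: 6 methyl (5S,6R,7R)-5,6,7-tris(TBSO)-8-hydroxyoctanoate
Conditions: CSA (0.2 equiv), MeOH/CH2Cl2 1:1, 0 °C, 1 h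
Reagents that add atoms: none
Why: Acid-catalysed methanolysis cleaves the unhindered primary TBS ether much faster than the three secondary ones.

**Step 5**
Reactants: 6
Product: 7 methyl (5S,6R,7S)-5,6,7-tris(TBSO)-8-oxooctanoate
Conditions: Dess–Martin periodinane, NaHCO3, CH2Cl2, 0 → 25 °C; used crude
Reagents that add atoms: none
Why: Mild, non-basic Dess–Martin oxidation of the primary alcohol gives the aldehyde without epimerising the α-silyloxy C7. (The descriptor at C7 changes from R to S only because C8 now outranks C6.)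

**Step 6**
Reactants: 8 (Z)-oct-2-en-1-ol
Product: 9 (Z)-1-bromooct-2-ene
Conditions: CBr4, PPh3, CH2Cl2, 0 °C; used immediately
Reagents that add atoms: carbon tetrabromide, BrC(Br)(Br)Br
Why: Appel SN2 substitution at the primary allylic carbon keeps the Z geometry.

**Step 7**
Reactants: 10 furan; 9
Product: 11 2-[(2Z)-oct-2-en-1-yl]furan
Conditions: n-BuLi, THF, −20 °C; then 9, −78 → 0 °C
Reagents that add atoms: none
Why: 2-Furyllithium alkylates the allylic bromide by SN2, which installs the C13–C20 chain with the Z-olefin intact.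

**Step 8**
Reactants: 11; 7
Product: 12 methyl (5S,6R,7R)-8-hydroxy-8-{5-[(2Z)-oct-2-en-1-yl]furan-2-yl}-5,6,7-tris(TBSO)octanoate, as a C8 epimeric mixture
Conditions: 11, n-BuLi, THF, −40 °C, 1 h; then 7, −78 °C
Reagents that add atoms: none
Why: Regioselective α-lithiation at the free C5 position of the 2-alkylfuran, then 1,2-addition to the aldehyde at −78 °C, which is far faster than attack on the remote methyl ester. The new carbinol stereocenter is destroyed in the next step, so the epimers converge.

**Step 9**
Reactants: 12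
Product: 13 methyl (5S,6R,7R,8S,12R,14Z)-12-hydroxy-9-oxo-5,6,7-tris(TBSO)prosta-10,14-dienoate, the 8-epimer of the target skeleton (C12-OH trans to the C8 chain)
Conditions: Dy(OTf)3 (5 mol %), MeCN/H2O 10:1, 80 °C, 1 h
Reagents that add atoms: none (water is a catalytic shuttle; net isomerisation)
Why: Piancatelli rearrangement: ionisation of the furylcarbinol, water addition and ring opening give a hydroxypentadienyl cation. Its 4π-conrotatory electrocyclization forms the C8–C12 bond and the C12 tertiary carbinol. The oxocarbenium OH rotates outward, giving OH trans to the C8 chain, and the C7 silyloxy stereocenter biases the sense of rotation, which sets C12.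

**Step 10**
Reactants: 13
Product: 14 methyl 10,11-epoxy-12-hydroxy-9-oxo-5,6,7-tris(TBSO)prost-14-enoate (epoxide diastereomers; C5–C8 and C12 as in 13)
Conditions: t-BuOOH, DBU (0.3 equiv), CH2Cl2, 0 °C
Reagents that add atoms: tert-butyl hydroperoxide, CC(C)(C)OO
Why: Weitz–Scheffer nucleophilic epoxidation is selective for the electron-poor enone over the isolated Z-olefin, and the methyl ester and silyl ethers are untouched. The epoxide stereochemistry is irrelevant because it is removed in Step 12.

**Step 11**
Reactants: 14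
Product: 15 methyl 10-chloro-11,12-dihydroxy-9-oxo-5,6,7-tris(TBSO)prost-14-enoate (C10/C11 diastereomers)
Conditions: LiCl (5 equiv), AcOH (10 equiv), THF, 25 °C
Reagents that add atoms: lithium chloride, [Li+].[Cl-]
Why: Acid-activated SN2 opening of the α,β-epoxy ketone by chloride at C10, which is activated by the C9 carbonyl. C11 is neopentyl to the quaternary C12 and is shielded from attack.

**Step 12**
Reactants: 15
Product: 16 methyl (5S,6R,7R,8R,12S,14Z)-10-chloro-12-hydroxy-9-oxo-5,6,7-tris(TBSO)prosta-10,14-dienoate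
Conditions: MsCl, Et3N, CH2Cl2, 0 °C; then DBU (1.5 equiv), 0 → 25 °C; chromatographic separation of C8 epimers
Reagents that add atoms: none
Why: The C11 secondary alcohol is mesylated (the C12 tertiary OH is not) and E1cB elimination through the acidic C10–H gives the 2-chloroenone, which is punaglandin's C10–C11 alkene. DBU also equilibrates C8 to the thermodynamic isomer, with the C8 chain cis to the smaller OH and trans to the C13 chain, which is the target configuration.

**Step 13**
Reactants: 16
Product: 17 methyl (5S,6R,7R,8R,12S,14Z)-10-chloro-5,6,7,12-tetrahydroxy-9-oxoprosta-10,14-dienoate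
Conditions: HF·pyridine, pyridine, THF, 25 °C, 24 h
Reagents that add atoms: none
Why: Buffered fluoride removes the three silyl ethers without touching the enone, vinyl chloride or Z-olefin, and avoids strongly basic conditions that would cause β-elimination.

**Step 14**
Reactants: 17
Product: 18 punaglandin 2
Conditions: Ac2O, pyridine, CH2Cl2, 0 → 25 °C
Reagents that add atoms: acetic anhydride, CC(=O)OC(C)=O
Why: The three secondary alcohols are acetylated; the hindered tertiary C12-OH, flanked by a quaternary-type centre, is not acylated without DMAP. The C5–C8 and C12 stereocenters are unchanged.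

## Compound list
1 | D-xylose | O=C[C@H](O)[C@@H](O)[C@H](O)CO | starting material
2 | (2-carboxyethyl)triphenylphosphonium bromide | OC(=O)CC[P+](c1ccccc1)(c1ccccc1)c1ccccc1.[Br-] | starting material
3 | (3Z,5S,6R,7R)-5,6,7,8-tetrahydroxyoct-3-enoic acid | OC(=O)C/C=C\[C@H](O)[C@@H](O)[C@H](O)CO | intermediate
4 | methyl (5S,6R,7R)-5,6,7,8-tetrahydroxyoctanoate | COC(=O)CCC[C@H](O)[C@@H](O)[C@H](O)CO | intermediate
5 | methyl 5,6,7,8-tetrakis(TBSO)octanoate | COC(=O)CCC[C@H](O[Si](C)(C)C(C)(C)C)[C@@H](O[Si](C)(C)C(C)(C)C)[C@H](O[Si](C)(C)C(C)(C)C)CO[Si](C)(C)C(C)(C)C | intermediate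
6 | methyl 5,6,7-tris(TBSO)-8-hydroxyoctanoate | COC(=O)CCC[C@H](O[Si](C)(C)C(C)(C)C)[C@@H](O[Si](C)(C)C(C)(C)C)[C@H](O[Si](C)(C)C(C)(C)C)CO | intermediate
7 | methyl (5S,6R,7S)-5,6,7-tris(TBSO)-8-oxooctanoate | COC(=O)CCC[C@H](O[Si](C)(C)C(C)(C)C)[C@@H](O[Si](C)(C)C(C)(C)C)[C@H](O[Si](C)(C)C(C)(C)C)C=O | intermediate
8 | (Z)-oct-2-en-1-ol | CCCCC/C=C\CO | starting material
9 | (Z)-1-bromooct-2-ene | CCCCC/C=C\CBr | intermediate
10 | furan | c1ccoc1 | starting material
11 | 2-[(2Z)-oct-2-en-1-yl]furan | CCCCC/C=C\Cc1ccco1 | intermediate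
12 | furylcarbinol (C8 epimeric mixture) | COC(=O)CCC[C@H](O[Si](C)(C)C(C)(C)C)[C@@H](O[Si](C)(C)C(C)(C)C)[C@H](O[Si](C)(C)C(C)(C)C)C(O)c1ccc(C/C=C\CCCCC)o1 | intermediate
13 | 8-epi-hydroxycyclopentenone (tris-TBS) | CCCCC/C=C\C[C@@]1(O)C=CC(=O)[C@H]1[C@@H](O[Si](C)(C)C(C)(C)C)[C@H](O[Si](C)(C)C(C)(C)C)[C@H](CCCC(=O)OC)O[Si](C)(C)C(C)(C)C | intermediate
14 | 10,11-epoxy ketone (tris-TBS; epoxide stereo undefined) | CCCCC/C=C\C[C@@]1(O)C2OC2C(=O)[C@H]1[C@@H](O[Si](C)(C)C(C)(C)C)[C@H](O[Si](C)(C)C(C)(C)C)[C@H](CCCC(=O)OC)O[Si](C)(C)C(C)(C)C | intermediate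
15 | 10-chloro-11-hydroxy ketone (tris-TBS; C10/C11 stereo undefined) | CCCCC/C=C\C[C@@]1(O)C(O)C(Cl)C(=O)[C@H]1[C@@H](O[Si](C)(C)C(C)(C)C)[C@H](O[Si](C)(C)C(C)(C)C)[C@H](CCCC(=O)OC)O[Si](C)(C)C(C)(C)C | intermediate
16 | 10-chloroenone, tris-TBS | CCCCC/C=C\C[C@@]1(O)C=C(Cl)C(=O)[C@@H]1[C@@H](O[Si](C)(C)C(C)(C)C)[C@H](O[Si](C)(C)C(C)(C)C)[C@H](CCCC(=O)OC)O[Si](C)(C)C(C)(C)C | intermediate
17 | triol chloroenone | CCCCC/C=C\C[C@@]1(O)C=C(Cl)C(=O)[C@@H]1[C@@H](O)[C@H](O)[C@H](CCCC(=O)OC)O | intermediate
18 | punaglandin 2 | CCCCC/C=C\C[C@@]1(O)C=C(Cl)C(=O)[C@@H]1[C@@H](OC(C)=O)[C@H](OC(C)=O)[C@H](CCCC(=O)OC)OC(C)=O | target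

**Total steps:** 14. **Longest linear sequence:** 12 (D-xylose, Steps 1–5, then 8–14).

## Three steps most likely to fail
1. **Step 9 (Piancatelli).** The C7-controlled sense of rotation may be poor, the TBS ethers may be partly lost at 80 °C, and the OH/chain trans preference may differ from assumed.
   Fallback: use the 5-unsubstituted furylcarbinol, where the Piancatelli closure is reliably trans. Oxidise the C12 alcohol to the 2-ene-1,4-dione, then add the (Z)-oct-2-enyl cerium or zinc reagent anti to the C8 chain to make the C12 tertiary alcohol.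
2. **Steps 11–12 (chlorination and elimination).** Chloride may open the epoxide at the wrong carbon, and DBU may cause β-elimination of the C7-OTBS or retro-aldol ring opening.
   Fallback: install chlorine before ring formation. Make 3-chlorofuran from 3-bromofuran (n-BuLi, C2Cl6), build the 2-lithio-3-chloro-5-alkylfuran, and carry the C10–Cl through the Piancatelli step.
3. **Step 1 (Wittig on unprotected xylose).** The β-carboxyethyl ylide can undergo retro-Michael loss of PPh3, and unprotected sugar lactols react sluggishly.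
   Fallback: methylenation of xylose (Ph3P=CH2), then silyl protection, then cross-metathesis of the terminal alkene with methyl but-3-enoate and hydrogenation, which gives the same C4–C1 chain.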